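**Plan**

- Retrosynthetic cuts, in order: the oxepane O–C16 bond (C3 hydroxyl onto a C16 triflate); C5=C6 of the oxonane (ring-closing metathesis, C7 ketone from a vinyl carbinol); then O–C2, C1–C2 and C9–C10 of the tetrahydrofuran in one Prins–pinacol step.
- Enabling feature: C11, the CHOAc carbon, is bonded to C10, a fusion carbon of the cis-fused tetrahydrofuran (O, C2, C1, C10, C9). Its oxygen is the carbonyl that remains when C9 shifts from C11 to C10, so no carbon has to be removed afterwards.
- Forward ring order: cyclohexene (Michael/aldol), tetrahydrofuran (diol 20 + aldehyde 25 → ketone 27), oxonane (metathesis), oxepane (etherification).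
- Stereochemistry: C15 and C3 from the chiral pool (1 and 21); C14 by catalyst-controlled Michael addition; C12 by trans alkylation; C11 of the diol by hydroxyl-directed epoxidation; C9 of the diol by chelate-controlled reduction; C1, C2, C9, C10 in the key step; C11–O by hydride addition from the convex face.

Key step: step 19

Remark: C1–C16 are the eunicellane-type locants of the target (C2/C9 ether carbons, C11 acetoxy carbon, C7 ketone); 1, 10 and 21 are taken as commercial; 13 and 32–38 are carried as epimer mixtures at a carbinol carbon that is oxidised later (C9 in 13, C7 in 32–38), and their SMILES leave that centre open.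

**Route**

Step 1
Reactants: 1 (S)-3-bromo-2-methylpropan-1-ol
Product: 2 (S)-[(3-bromo-2-methylpropoxy)methyl]benzene
Conditions: BnOC(=NH)CCl3, TfOH (cat.), cyclohexane/CH2Cl2, 0 °C to rt
Reagents that add atoms: benzyl 2,2,2-trichloroacetimidate, N=C(OCc1ccccc1)C(Cl)(Cl)Cl
Why: Acid-catalysed O-benzylation with the trichloroacetimidate avoids an alkoxide, which would close the bromo alcohol to an oxetane; C15 is untouched.

Step 2
Reactants: 2 (S)-[(3-bromo-2-methylpropoxy)methyl]benzene
Product: 4 (R)-4-(benzyloxy)-3-methylbutanal, via Grignard reagent 3 (not isolated)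
Conditions: Mg, I2 (cat.), THF, 40 °C; then DMF, 0 °C; 1 M HCl
Reagents that add atoms: N,N-dimethylformamide, CN(C)C=O
Why: Bouveault formylation of a primary Grignard reagent adds the future C1 as the aldehyde carbon without touching C15.

Step 3
Reactants: 4 (R)-4-(benzyloxy)-3-methylbutanal
Product: 6 (R)-4-[(R)-1-(benzyloxy)propan-2-yl]cyclohex-2-en-1-one, via keto aldehyde 5 (not isolated)
Conditions: but-3-en-2-one (1.5 equiv), (S)-2-[methoxy(diphenyl)methyl]pyrrolidine (5 mol %), ethyl 3,4-dihydroxybenzoate (20 mol %), neat, 4 °C; then LiOH (cat.), i-PrOH, rt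
Reagents that add atoms: but-3-en-2-one, CC(=O)C=C
Why: Enamine-catalysed Michael addition followed by intramolecular aldol condensation (Robinson-type annulation); C14 is set by the (S)-prolinol ether, whose E-enamine is attacked on the face away from the diarylmethyl group.

Step 4
Reactants: 6 (R)-4-[(R)-1-(benzyloxy)propan-2-yl]cyclohex-2-en-1-one
Product: 7 (4R,6R)-4-[(R)-1-(benzyloxy)propan-2-yl]-6-methylcyclohex-2-en-1-one
Conditions: LDA, THF, −78 °C; MeI, −78 to −40 °C
Reagents that add atoms: iodomethane, CI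
Why: Kinetic alkylation of the cross-conjugated α'-enolate; MeI should add axially with the C14 group pseudoequatorial, which gives the 4,6-trans product and sets C12.

Step 5
Reactants: 7 (4R,6R)-4-[(R)-1-(benzyloxy)propan-2-yl]-6-methylcyclohex-2-en-1-one
Product: 9 4-[(R)-1-(benzyloxy)propan-2-yl]-6-methylcyclohex-1-en-1-yl trifluoromethanesulfonate, via lithium enolate 8 (not isolated)
Conditions: L-Selectride, THF, −78 °C; then PhNTf2, −78 to 0 °C
Reagents that add atoms: N-phenylbis(trifluoromethanesulfonimide), O=S(=O)(N(c1ccccc1)S(=O)(=O)C(F)(F)F)C(F)(F)F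
Why: Conjugate reduction of the β-unsubstituted enone gives the C11–C10 enolate regiospecifically and O-triflation traps it, so C12 is never enolised.

Step 6
Reactants: 10 propane-1,3-diol
Product: 11 3-[(triisopropylsilyl)oxy]propan-1-ol
Conditions: TIPSCl (1 equiv), imidazole, CH2Cl2, 0 °C to rt, diol in excess
Reagents that add atoms: chlorotriisopropylsilane, CC(C)[Si](Cl)(C(C)C)C(C)C
Why: Statistical mono-silylation of a symmetric diol used in excess.

Step 7
Reactants: 11 3-[(triisopropylsilyl)oxy]propan-1-ol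
Product: 12 3-[(triisopropylsilyl)oxy]propanal
Conditions: Dess–Martin periodinane, CH2Cl2, 0 °C to rt
Reagents that add atoms: none
Why: Dess–Martin oxidation of a primary alcohol stops at the aldehyde under neutral conditions.

Step 8
Reactants: 9 vinyl triflate; 12 3-[(triisopropylsilyl)oxy]propanal
Product: 13 1-{4-[(R)-1-(benzyloxy)propan-2-yl]-6-methylcyclohex-1-en-1-yl}-3-[(triisopropylsilyl)oxy]propan-1-ol (C9 epimers)
Conditions: CrCl2 (4 equiv), NiCl2 (1 mol %), DMF, rt
Reagents that add atoms: none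
Why: Nozaki–Hiyama–Kishi coupling of an alkenyl triflate with an aldehyde forms C11–C9; no control at C9 is needed because step 9 removes that centre.

Step 9
Reactants: 13 allylic alcohols (C9 epimers)
Product: 14 1-{4-[(R)-1-(benzyloxy)propan-2-yl]-6-methylcyclohex-1-en-1-yl}-3-[(triisopropylsilyl)oxy]propan-1-one
Conditions: Dess–Martin periodinane, CH2Cl2, 0 °C to rt
Reagents that add atoms: none
Why: Dess–Martin oxidation converges both epimers on one enone without base, which the β-silyloxy ketone would not tolerate.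

Step 10
Reactants: 14 enone
Product: 15 (R)-1-{4-[(R)-1-(benzyloxy)propan-2-yl]-6-methylcyclohex-1-en-1-yl}-3-[(triisopropylsilyl)oxy]propan-1-ol
Conditions: (S)-Me-CBS (20 mol %), catecholborane, toluene, −78 °C
Reagents that add atoms: none
Why: Corey–Bakshi–Shibata reduction with the cyclohexenyl group as the large substituent should give the (R)-carbinol, a temporary C9 centre chosen so that the next step is matched.

Step 11
Reactants: 15 (R)-allylic alcohol
Product: 16 erythro 10,11-epoxy alcohol (epoxide on the ring face anti to the C12 methyl, C9 R)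
Conditions: VO(acac)2 (5 mol %), t-BuOOH, CH2Cl2, 0 °C to rt
Reagents that add atoms: tert-butyl hydroperoxide, CC(C)(C)OO
Why: Hydroxyl-directed vanadium epoxidation (Sharpless); the erythro transition state with C9–H next to C12 delivers oxygen to the face opposite the pseudoaxial C12 methyl, so directing group and ring bias agree and C11 is set.

Step 12
Reactants: 16 erythro epoxy alcohol
Product: 18 (1S,4R,6R)-4-[(R)-1-(benzyloxy)propan-2-yl]-1-{(R)-1-hydroxy-3-[(triisopropylsilyl)oxy]propyl}-6-methylcyclohex-2-en-1-ol, via hydroxy selenide 17 (not isolated)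
Conditions: (PhSe)2, NaBH4, EtOH, reflux; then 30% H2O2, THF, 0 °C to rt
Reagents that add atoms: none
Why: Sharpless–Lauer sequence: selenolate opens the epoxide at secondary C10 with inversion and the selenoxide syn-eliminates towards C1, the only β-hydrogen available, which gives the C10=C1 alkene and leaves the C11–O bond untouched.

Step 13
Reactants: 18 erythro diol
Product: 19 1-{(1S,4R,6R)-4-[(R)-1-(benzyloxy)propan-2-yl]-1-hydroxy-6-methylcyclohex-2-en-1-yl}-3-[(triisopropylsilyl)oxy]propan-1-one
Conditions: IBX, DMSO, rt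
Reagents that add atoms: none
Why: IBX oxidises the secondary carbinol of a 1,2-diol to the α-hydroxy ketone without glycol cleavage, removing the temporary C9 centre.

Step 14
Reactants: 19 α-hydroxy ketone
Product: 20 (1S,4R,6R)-4-[(R)-1-(benzyloxy)propan-2-yl]-1-{(S)-1-hydroxy-3-[(triisopropylsilyl)oxy]propyl}-6-methylcyclohex-2-en-1-ol (threo diol)
Conditions: Zn(BH4)2, Et2O, −20 °C
Reagents that add atoms: none
Why: Chelation-controlled reduction of an α-hydroxy ketone (Nakata–Oishi); hydride should reach the zinc chelate from the side of the flat vinylic C10–H, away from C12 and its cis methyl, which sets C9 as S.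

Step 15
Reactants: 21 (R)-2-methylglycidol
Product: 22 (S)-2-methylpent-4-ene-1,2-diol
Conditions: vinylMgBr (3 equiv), CuI (10 mol %), THF, −30 to 0 °C
Reagents that add atoms: vinylmagnesium bromide, C=C[Mg]Br
Why: Copper-catalysed Grignard opening of the epoxide at its CH2 carbon leaves the quaternary centre (future C3) unchanged.

Step 16
Reactants: 22 (S)-2-methylpent-4-ene-1,2-diol
Product: 23 (4S)-4-methyl-2-phenyl-4-(prop-2-en-1-yl)-1,3-dioxolane (both C2 epimers)
Conditions: PhCH(OMe)2, PPTS (cat.), CH2Cl2, rt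
Reagents that add atoms: benzaldehyde dimethyl acetal, COC(OC)c1ccccc1
Why: Acid-catalysed transacetalisation gives the benzylidene acetal of the 1,2-diol.

Step 17
Reactants: 23 benzylidene acetal
Product: 24 (S)-2-(benzyloxy)-2-methylpent-4-en-1-ol
Conditions: DIBAL-H, CH2Cl2, 0 °C to rt
Reagents that add atoms: none
Why: Reductive acetal opening: aluminium binds the less hindered primary oxygen, so the benzyl group stays on the tertiary oxygen and the primary alcohol is freed.

Step 18
Reactants: 24 (S)-2-(benzyloxy)-2-methylpent-4-en-1-ol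
Product: 25 (S)-2-(benzyloxy)-2-methylpent-4-enal
Conditions: Dess–Martin periodinane, CH2Cl2, 0 °C to rt
Reagents that add atoms: none
Why: Dess–Martin oxidation; the α-carbon is quaternary and cannot epimerise.

Step 19
Reactants: 20 threo diol; 25 (S)-2-(benzyloxy)-2-methylpent-4-enal
Product: 27 cis-fused hexahydroisobenzofuran-4-one (C11 ketone; C2 bears the (S)-2-(benzyloxy)pent-4-en-2-yl group, C9 the 2-[(triisopropylsilyl)oxy]ethyl group, C14 the (R)-1-(benzyloxy)propan-2-yl group, C12 a methyl cis to C9), via dioxolane acetal 26 (not isolated)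
Conditions: CSA (10 mol %), MgSO4, CH2Cl2, 0 °C; then SnCl4 (2 equiv), CH2Cl2, −78 to −20 °C
Reagents that add atoms: none
Why: The acetal ionises at C2 to the (E)-oxocarbenium ion on O9, C2 bonds to C1 of the ring alkene and C9 moves from C11 to C10 while O11 becomes the ketone; because C10 cannot hold a stabilised cation this should run as a concerted Prins–pinacol event or as a 2-oxonia-Cope shift followed by aldol closure of the C11 enol onto the C9 oxocarbenium carbon, and both paths lead to 27. The closest known reaction is the Overman Prins cyclisation–pinacol rearrangement of allylic diol acetals to 3-acyltetrahydrofurans. The tetrahydrofuran closes in the last bond-forming event (1,2-shift of C9, or 5-exo attack of enol carbon C10 on the oxocarbenium ion) after a six-membered array C2–O–C9–C11–C10–C1 that is bridged across the cyclohexene. C1 and C10 are set by C11 of 20: C9 sits on the ring face anti to the C14 side chain and both new bonds must form on that face, which gives the cis fusion; C2 and C9 are set by the exo placement of the C3 and C8 groups in the bridged array (boat-like oxane, away from C12–C14), which gives the 2,5-cis ether with both groups on the convex face, C9 keeping the configuration of the threo diol. The step needs ionisation at the acetal carbon and not at the tertiary allylic C11–O bond, and no enolisation of 27 towards C12; only the oxocarbenium ion on O9 can reach the alkene productively, and low temperature with short exposure to SnCl4 protects C12.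

Step 20
Reactants: 27 C11 ketone
Product: 28 C11 alcohol (hydroxyl cis to C10–C9 and to the C12 methyl)
Conditions: L-Selectride, THF, −78 °C
Reagents that add atoms: none
Why: Bulky-hydride reduction from the convex face, opposite the fused tetrahydrofuran and both flanking cis substituents, sets C11 with oxygen on the hindered face.

Step 21
Reactants: 28 C11 alcohol
Product: 29 C11 acetate
Conditions: Ac2O, Et3N, DMAP (cat.), CH2Cl2, rt
Reagents that add atoms: acetic anhydride, CC(=O)OC(C)=O
Why: DMAP-catalysed acylation installs the acetate of the target on the only free hydroxyl.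

Step 22
Reactants: 29 C11 acetate
Product: 30 primary C7 alcohol
Conditions: HF·pyridine, THF/pyridine, 0 °C to rt
Reagents that add atoms: none
Why: Fluoride-mediated desilylation removes the primary TIPS ether; acetate, benzyl ethers and alkene are inert.

Step 23
Reactants: 30 primary C7 alcohol
Product: 31 C7 aldehyde
Conditions: Dess–Martin periodinane, CH2Cl2, 0 °C to rt
Reagents that add atoms: none
Why: Dess–Martin oxidation under non-basic conditions avoids β-elimination of the C9 ether oxygen.

Step 24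
Reactants: 31 C7 aldehyde
Product: 32 C7 vinyl carbinol (C7 epimers)
Conditions: vinyl bromide, CrCl2, NiCl2 (cat.), DMF/DMSO, rt
Reagents that add atoms: bromoethene, C=CBr
Why: Nozaki–Hiyama–Kishi vinylation adds to the aldehyde and leaves the acetate alone; C7 needs no control because it becomes the ketone.

Step 25
Reactants: 32 C7 vinyl carbinol
Product: 33 C7 tert-butyldimethylsilyl ether
Conditions: TBSOTf, 2,6-lutidine, CH2Cl2, −78 to 0 °C
Reagents that add atoms: tert-butyldimethylsilyl trifluoromethanesulfonate, CC(C)(C)[Si](C)(C)OS(=O)(=O)C(F)(F)F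
Why: Silylation masks the C7 oxygen so that no C7 ketone can form a transannular hemiketal with the C3 hydroxyl during oxepane closure.

Step 26
Reactants: 33 diene
Product: 34 (Z)-oxonene (C5=C6), C7 silyl ether
Conditions: Grubbs second-generation catalyst (10 mol %), CH2Cl2 (2 mM), 40 °C
Reagents that add atoms: none
Why: Ring-closing metathesis between the C3 allyl and C7 vinyl groups, held close by the cis-2,5-disubstituted tetrahydrofuran, closes the nine-membered ether ring with loss of ethene.

Step 27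
Reactants: 34 oxonene
Product: 35 C3/C16 diol with saturated oxonane
Conditions: H2 (1 atm), 10% Pd/C, EtOAc, rt
Reagents that add atoms: none
Why: Catalytic hydrogenation saturates C5=C6 and hydrogenolyses both benzyl ethers in one operation; the silyl ether and acetate are stable.

Step 28
Reactants: 35 C3/C16 diol
Product: 37 oxepane (C16–O–C3), C7 silyl ether, via primary triflate 36 (not isolated)
Conditions: Tf2O (1.1 equiv), 2,6-lutidine, CH2Cl2, −78 °C to rt
Reagents that add atoms: none
Why: Selective triflation of the primary C16 hydroxyl and intramolecular Williamson-type displacement by the tertiary C3 hydroxyl (7-exo-tet) closes the oxepane; C3 keeps its configuration because its oxygen is the nucleophile.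

Step 29
Reactants: 37 oxepane silyl ether
Product: 38 C7 alcohol (C7 epimers)
Conditions: HF·pyridine, THF, 0 °C to rt
Reagents that add atoms: none
Why: Fluoride-mediated cleavage of the secondary silyl ether under conditions that spare the acetate.

Step 30
Reactants: 38 C7 alcohol
Product: 39 CNP0288436.2
Conditions: Dess–Martin periodinane, CH2Cl2, 0 °C to rt
Reagents that add atoms: none
Why: Dess–Martin oxidation converges both C7 epimers on the ketone without base, which the β-alkoxy ketone would not tolerate.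

**Compound list**

1 | (S)-3-bromo-2-methylpropan-1-ol | BrC[C@@H](C)CO | starting material
2 | (S)-[(3-bromo-2-methylpropoxy)methyl]benzene | BrC[C@@H](C)COCc1ccccc1 | intermediate
3 | [(S)-3-(benzyloxy)-2-methylpropyl]magnesium bromide (not isolated) | Br[Mg]C[C@@H](C)COCc1ccccc1 | intermediate
4 | (R)-4-(benzyloxy)-3-methylbutanal | O=CC[C@@H](C)COCc1ccccc1 | intermediate
5 | (S)-2-[(R)-1-(benzyloxy)propan-2-yl]-5-oxohexanal (not isolated) | O=C[C@@H](CCC(C)=O)[C@@H](C)COCc1ccccc1 | intermediate
6 | (R)-4-[(R)-1-(benzyloxy)propan-2-yl]cyclohex-2-en-1-one | O=C1C=C[C@@H](CC1)[C@@H](C)COCc1ccccc1 | intermediate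
7 | (4R,6R)-4-[(R)-1-(benzyloxy)propan-2-yl]-6-methylcyclohex-2-en-1-one | O=C1C=C[C@@H](C[C@H]1C)[C@@H](C)COCc1ccccc1 | intermediate
8 | lithium enolate from conjugate reduction of 7 (not isolated) | [Li]OC1=CC[C@@H](C[C@H]1C)[C@@H](C)COCc1ccccc1 | intermediate
9 | 4-[(R)-1-(benzyloxy)propan-2-yl]-6-methylcyclohex-1-en-1-yl trifluoromethanesulfonate (C12, C14 as in 7) | O=S(=O)(OC1=CC[C@@H](C[C@H]1C)[C@@H](C)COCc1ccccc1)C(F)(F)F | intermediate
10 | propane-1,3-diol | OCCCO | starting material
11 | 3-[(triisopropylsilyl)oxy]propan-1-ol | OCCCO[Si](C(C)C)(C(C)C)C(C)C | intermediate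
12 | 3-[(triisopropylsilyl)oxy]propanal | O=CCCO[Si](C(C)C)(C(C)C)C(C)C | intermediate
13 | cyclohexenyl carbinol, C9 epimers | OC(CCO[Si](C(C)C)(C(C)C)C(C)C)C1=CC[C@@H](C[C@H]1C)[C@@H](C)COCc1ccccc1 | intermediate
14 | cyclohexenyl ketone (C9 ketone) | O=C(CCO[Si](C(C)C)(C(C)C)C(C)C)C1=CC[C@@H](C[C@H]1C)[C@@H](C)COCc1ccccc1 | intermediate
15 | (R)-cyclohexenyl carbinol (C9 R) | O[C@H](CCO[Si](C(C)C)(C(C)C)C(C)C)C1=CC[C@@H](C[C@H]1C)[C@@H](C)COCc1ccccc1 | intermediate
16 | erythro 10,11-epoxy alcohol (epoxide anti to C12 methyl, C9 R) | O[C@H](CCO[Si](C(C)C)(C(C)C)C(C)C)[C@@]12O[C@@H]1C[C@@H](C[C@H]2C)[C@@H](C)COCc1ccccc1 | intermediate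
17 | C10 phenylselanyl C9,C11-diol (not isolated) | O[C@H](CCO[Si](C(C)C)(C(C)C)C(C)C)[C@@]1(O)[C@@H]([Se]c2ccccc2)C[C@@H](C[C@H]1C)[C@@H](C)COCc1ccccc1 | intermediate
18 | (1S,4R,6R)-4-[(R)-1-(benzyloxy)propan-2-yl]-1-{(R)-1-hydroxy-3-[(triisopropylsilyl)oxy]propyl}-6-methylcyclohex-2-en-1-ol (erythro diol) | O[C@]1([C@H](O)CCO[Si](C(C)C)(C(C)C)C(C)C)C=C[C@H]([C@@H](C)COCc2ccccc2)C[C@H]1C | intermediate
19 | 1-{(1S,4R,6R)-4-[(R)-1-(benzyloxy)propan-2-yl]-1-hydroxy-6-methylcyclohex-2-en-1-yl}-3-[(triisopropylsilyl)oxy]propan-1-one | O[C@]1(C(=O)CCO[Si](C(C)C)(C(C)C)C(C)C)C=C[C@H]([C@@H](C)COCc2ccccc2)C[C@H]1C | intermediate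
20 | (1S,4R,6R)-4-[(R)-1-(benzyloxy)propan-2-yl]-1-{(S)-1-hydroxy-3-[(triisopropylsilyl)oxy]propyl}-6-methylcyclohex-2-en-1-ol (threo diol) | O[C@]1([C@@H](O)CCO[Si](C(C)C)(C(C)C)C(C)C)C=C[C@H]([C@@H](C)COCc2ccccc2)C[C@H]1C | intermediate
21 | (R)-2-methylglycidol [(R)-(2-methyloxiran-2-yl)methanol] | OC[C@]1(C)CO1 | starting material
22 | (S)-2-methylpent-4-ene-1,2-diol | OC[C@@](C)(O)CC=C | intermediate
23 | (4S)-4-methyl-2-phenyl-4-(prop-2-en-1-yl)-1,3-dioxolane (both C2 epimers) | C=CC[C@@]1(C)COC(c2ccccc2)O1 | intermediate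
24 | (S)-2-(benzyloxy)-2-methylpent-4-en-1-ol | OC[C@@](C)(OCc1ccccc1)CC=C | intermediate
25 | (S)-2-(benzyloxy)-2-methylpent-4-enal | O=C[C@@](C)(OCc1ccccc1)CC=C | intermediate
26 | spiro-dioxolane acetal of 20 and 25, both acetal epimers (not isolated) | C=CC[C@](C)(OCc1ccccc1)C1O[C@@H](CCO[Si](C(C)C)(C(C)C)C(C)C)[C@@]2(O1)C=C[C@H]([C@@H](C)COCc1ccccc1)C[C@H]2C | intermediate
27 | cis-fused hexahydroisobenzofuran-4-one (C11 ketone) with C2, C9, C12 and C14 substituents | O=C1[C@@H]2[C@H]([C@H]([C@@H](C)COCc3ccccc3)C[C@H]1C)[C@H](O[C@H]2CCO[Si](C(C)C)(C(C)C)C(C)C)[C@@](C)(OCc3ccccc3)CC=C | intermediate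
28 | C11 alcohol of 27 (OH cis to C9 and C12 methyl) | O[C@H]1[C@@H]2[C@H]([C@H]([C@@H](C)COCc3ccccc3)C[C@H]1C)[C@H](O[C@H]2CCO[Si](C(C)C)(C(C)C)C(C)C)[C@@](C)(OCc3ccccc3)CC=C | intermediate
29 | C11 acetate | CC(=O)O[C@H]1[C@@H]2[C@H]([C@H]([C@@H](C)COCc3ccccc3)C[C@H]1C)[C@H](O[C@H]2CCO[Si](C(C)C)(C(C)C)C(C)C)[C@@](C)(OCc3ccccc3)CC=C | intermediate
30 | C11 acetate, primary C7 alcohol | CC(=O)O[C@H]1[C@@H]2[C@H]([C@H]([C@@H](C)COCc3ccccc3)C[C@H]1C)[C@H](O[C@H]2CCO)[C@@](C)(OCc3ccccc3)CC=C | intermediate
31 | C11 acetate, C7 aldehyde | CC(=O)O[C@H]1[C@@H]2[C@H]([C@H]([C@@H](C)COCc3ccccc3)C[C@H]1C)[C@H](O[C@H]2CC=O)[C@@](C)(OCc3ccccc3)CC=C | intermediate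
32 | C7 vinyl carbinol (C7 epimers) | CC(=O)O[C@H]1[C@@H]2[C@H]([C@H]([C@@H](C)COCc3ccccc3)C[C@H]1C)[C@H](O[C@H]2CC(O)C=C)[C@@](C)(OCc3ccccc3)CC=C | intermediate
33 | C7 TBS ether of 32 | CC(=O)O[C@H]1[C@@H]2[C@H]([C@H]([C@@H](C)COCc3ccccc3)C[C@H]1C)[C@H](O[C@H]2CC(O[Si](C)(C)C(C)(C)C)C=C)[C@@](C)(OCc3ccccc3)CC=C | intermediate
34 | (Z)-oxonene, C7 TBS ether, both benzyl ethers in place | CC(=O)O[C@H]1[C@@H]2[C@H]([C@H]([C@@H](C)COCc3ccccc3)C[C@H]1C)[C@@H]1O[C@H]2CC(O[Si](C)(C)C(C)(C)C)/C=C\C[C@]1(C)OCc1ccccc1 | intermediate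
35 | saturated oxonane, C3 tertiary alcohol, C16 primary alcohol, C7 TBS ether | CC(=O)O[C@H]1[C@@H]2[C@H]([C@H]([C@@H](C)CO)C[C@H]1C)[C@@H]1O[C@H]2CC(O[Si](C)(C)C(C)(C)C)CCC[C@]1(C)O | intermediate
36 | C16 triflate of 35 (not isolated) | CC(=O)O[C@H]1[C@@H]2[C@H]([C@H]([C@@H](C)COS(=O)(=O)C(F)(F)F)C[C@H]1C)[C@@H]1O[C@H]2CC(O[Si](C)(C)C(C)(C)C)CCC[C@]1(C)O | intermediate
37 | tetracyclic oxepane, C7 TBS ether | CC(=O)O[C@H]1[C@@H]2[C@@H]3[C@@H](C[C@H]1C)[C@@H](C)CO[C@@]1(C)CCCC(O[Si](C)(C)C(C)(C)C)C[C@@H]2O[C@@H]31 | intermediate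
38 | tetracyclic C7 alcohol | CC(=O)O[C@H]1[C@@H]2[C@@H]3[C@@H](C[C@H]1C)[C@@H](C)CO[C@@]1(C)CCCC(O)C[C@@H]2O[C@@H]31 | intermediate
39 | CNP0288436.2 | CC(=O)O[C@H]1[C@@H]2[C@@H]3[C@@H](C[C@H]1C)[C@@H](C)CO[C@@]1(C)CCCC(=O)C[C@@H]2O[C@@H]31 | target

**Totals and risks**

Total step count: 30. Longest linear sequence: 24 steps (steps 1–5, 8–14, 19–30).

Most likely to fail, riskiest first:

1. Step 19. The tertiary allylic C11–O bond may ionise instead of the acetal C–O bond, or C–C bond formation at the unactivated ring alkene may be slow enough for the acetal to revert or for C12 to epimerise in the product. The fallback forms the same three bonds in two stages by a homoaldol route (Hoppe-type). It sets out from enone 7. Luche reduction should give allylic alcohol F1, and carbamoylation (i-Pr2NCOCl, NaH) the N,N-diisopropylcarbamate F2. Deprotonation at C11 (s-BuLi, TMEDA), exchange to titanium with ClTi(Oi-Pr)3 and addition of aldehyde 25 at C1, anti to the C14 side chain, should give (Z)-enol carbamate F3. Condensation of F3 with aldehyde 12 under BF3·OEt2 forms the oxocarbenium ion on the C2 oxygen, which the enol carbamate closes to the tetrahydrofuran with release of the C11 ketone. The fallback comes back to the route at 27.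

2. Step 14. Facial selectivity in the hydride addition to the zinc chelate may be poor, returning part of the material as the erythro diol. The fallback sets C9 by reagent control before the alkene is shifted. It sets out from epoxy alcohol 16. Dess–Martin oxidation should give epoxy ketone F4, and (R)-Me-CBS/catecholborane reduction the threo epoxy alcohol F5. Selenolate opening and selenoxide elimination as in step 12, through hydroxy selenide F6, then lead back to the route at 20.

3. Step 26. Intermolecular metathesis (oligomerisation) or isomerisation of the allyl group may outrun closure of the nine-membered ring. The fallback closes the ring by C6–C7 bond formation with chromium instead. It sets out from acetate 29. Ozonolysis (O3, then PPh3) should give aldehyde F7, and Stork–Zhao olefination (Ph3P=CHI) the (Z)-vinyl iodide F8. Desilylation (HF·pyridine) gives alcohol F9 and Dess–Martin oxidation the iodo aldehyde F10. Intramolecular Nozaki–Hiyama–Kishi reaction at high dilution should give cyclic allylic alcohol F11, and silylation with TBSOTf comes back to the route at 34.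

Further compounds
F1 | step 19 | allylic alcohol from 7 (either C11 epimer) | OC1C=C[C@@H](C[C@H]1C)[C@@H](C)COCc1ccccc1
F2 | step 19 | N,N-diisopropylcarbamate of F1 | CC(C)N(C(C)C)C(=O)OC1C=C[C@@H](C[C@H]1C)[C@@H](C)COCc1ccccc1
F3 | step 19 | (Z)-enol carbamate homoaldol adduct (C1–C2 bond, free C2 hydroxyl) | CC(C)N(C(C)C)C(=O)OC1=C[C@@H]([C@H](O)[C@@](C)(OCc2ccccc2)CC=C)[C@@H](C[C@H]1C)[C@@H](C)COCc1ccccc1
F4 | step 14 | 10,11-epoxy C9 ketone | O=C(CCO[Si](C(C)C)(C(C)C)C(C)C)[C@@]12O[C@@H]1C[C@@H](C[C@H]2C)[C@@H](C)COCc1ccccc1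
F5 | step 14 | threo 10,11-epoxy alcohol (C9 S) | O[C@@H](CCO[Si](C(C)C)(C(C)C)C(C)C)[C@@]12O[C@@H]1C[C@@H](C[C@H]2C)[C@@H](C)COCc1ccccc1
F6 | step 14 | C10 phenylselanyl threo diol (not isolated) | O[C@@H](CCO[Si](C(C)C)(C(C)C)C(C)C)[C@@]1(O)[C@@H]([Se]c2ccccc2)C[C@@H](C[C@H]1C)[C@@H](C)COCc1ccccc1
F7 | step 26 | C5 aldehyde from ozonolysis of 29 | CC(=O)O[C@H]1[C@@H]2[C@H]([C@H]([C@@H](C)COCc3ccccc3)C[C@H]1C)[C@H](O[C@H]2CCO[Si](C(C)C)(C(C)C)C(C)C)[C@@](C)(OCc3ccccc3)CC=O
F8 | step 26 | (Z)-vinyl iodide (C5=C6–I) | CC(=O)O[C@H]1[C@@H]2[C@H]([C@H]([C@@H](C)COCc3ccccc3)C[C@H]1C)[C@H](O[C@H]2CCO[Si](C(C)C)(C(C)C)C(C)C)[C@@](C)(OCc3ccccc3)C/C=C\I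
F9 | step 26 | (Z)-vinyl iodide, primary C7 alcohol | CC(=O)O[C@H]1[C@@H]2[C@H]([C@H]([C@@H](C)COCc3ccccc3)C[C@H]1C)[C@H](O[C@H]2CCO)[C@@](C)(OCc3ccccc3)C/C=C\I
F10 | step 26 | (Z)-vinyl iodide, C7 aldehyde | CC(=O)O[C@H]1[C@@H]2[C@H]([C@H]([C@@H](C)COCc3ccccc3)C[C@H]1C)[C@H](O[C@H]2CC=O)[C@@](C)(OCc3ccccc3)C/C=C\I
F11 | step 26 | (Z)-oxonene C7 alcohol (C7 epimers) | CC(=O)O[C@H]1[C@@H]2[C@H]([C@H]([C@@H](C)COCc3ccccc3)C[C@H]1C)[C@@H]1O[C@H]2CC(O)/C=C\C[C@]1(C)OCc1ccccc1
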